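**Retrosynthetic overview** (flavanone numbering, primes for the second unit)

1. Target 13 is the meso (2S,3R,2'R,3'S) trans,trans-3,3'-biflavanone; its four phenols travel as benzyl ethers and are released last by hydrogenolysis.
2. Both pyranone rings (ring C and ring C') are cut at O1–C8a and C3–C4 (and O1'–C8a', C3'–C4'), which leads back to the meso 1,4-diarylbut-2-yne-1,4-diol 7 and two molecules of 4-(benzyloxy)-2-fluorobenzaldehyde 9.
3. Enabling feature: C4(=O)–C3–C3'–C4'(=O) is a 1,4-diketone, i.e. the oxidation level of one C≡C plus two CHO groups, and each ketone sits ortho to the ring-A ether oxygen (C4–C4a–C8a–O1), so one 2-fluorobenzaldehyde supplies both the SNAr carbon C8a and the acyl-anion carbon C4.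
4. Ring order: double SNAr etherification, then carbene-catalysed alkyne hydroacylation closes ring C and an intramolecular Stetter reaction closes ring C', all in one flask; C3/C3' settle trans to the C2/C2' aryl groups.
5. The meso diol 7 comes from two catalyst-controlled alkynylations of 4-(benzyloxy)benzaldehyde with antipodal ligands.

Key step: step 7

Remark: 7 is meso, so the absolute sense of the two alkynylations is immaterial as long as steps 1 and 4 use antipodal ligands. Descriptors of 3–6 are written for the (S,S)-ligand delivering (1R)-3; if the facial sense were the opposite, they would all invert and the same 7 would result.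

**Step 1**
Reactants: 1 4-(benzyloxy)benzaldehyde; 2 ethynyltrimethylsilane
Product: 3 (1R)-1-[4-(benzyloxy)phenyl]-3-(trimethylsilyl)prop-2-yn-1-ol
Conditions: ZnMe2 (3 equiv), (S,S)-ProPhenol [2,6-bis{[(2S)-2-(hydroxydiphenylmethyl)pyrrolidin-1-yl]methyl}-4-methylphenol] (10 mol %), Ph3PO (20 mol %), toluene, 4 °C; aq NH4Cl
Reagents that add atoms: none
Why: Catalytic enantioselective alkynylation of an aromatic aldehyde by the alkynylzinc of 2 inside the dinuclear zinc–ProPhenol pocket, which selects one aldehyde face and so sets the carbinol center that becomes C2 of the target.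

**Step 2**
Reactants: 3 (1R)-1-[4-(benzyloxy)phenyl]-3-(trimethylsilyl)prop-2-yn-1-ol
Product: 4 tert-butyl{[(1R)-1-[4-(benzyloxy)phenyl]-3-(trimethylsilyl)prop-2-yn-1-yl]oxy}dimethylsilane
Conditions: TBSCl, imidazole, DMF, rt
Reagents that add atoms: tert-butyldimethylsilyl chloride, CC(C)(C)[Si](C)(C)Cl
Why: Standard imidazole-promoted O-silylation, which keeps the hydroxyl from consuming ZnMe2 in step 4 and does not touch the stereocenter.

**Step 3**
Reactants: 4 tert-butyl{[(1R)-1-[4-(benzyloxy)phenyl]-3-(trimethylsilyl)prop-2-yn-1-yl]oxy}dimethylsilane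
Product: 5 tert-butyl{[(1S)-1-[4-(benzyloxy)phenyl]prop-2-yn-1-yl]oxy}dimethylsilane
Conditions: K2CO3 (0.2 equiv), MeOH–THF, rt
Reagents that add atoms: none
Why: Methoxide-mediated protodesilylation cleaves the alkynyl C–Si bond while the hindered O–TBS ether survives; the center is untouched and its descriptor changes from R to S only because ethynyl now ranks below aryl.

**Step 4**
Reactants: 5 tert-butyl{[(1S)-1-[4-(benzyloxy)phenyl]prop-2-yn-1-yl]oxy}dimethylsilane (1.5 equiv, excess recovered); 1 4-(benzyloxy)benzaldehyde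
Product: 6 (1S,4R)-1,4-bis[4-(benzyloxy)phenyl]-4-{[tert-butyl(dimethyl)silyl]oxy}but-2-yn-1-ol
Conditions: ZnMe2 (2 equiv), (R,R)-ProPhenol (20 mol %), Ph3PO (40 mol %), toluene, 4 °C to rt; aq NH4Cl
Reagents that add atoms: none
Why: Second ProPhenol-catalysed alkynylation with the antipodal ligand, so that reagent control (the existing center lies across the linear alkyne and exerts no bias) installs the new carbinol with the opposite spatial sense and creates the meso 1,4-relationship that becomes C2/C2'.

**Step 5**
Reactants: 6 (1S,4R)-1,4-bis[4-(benzyloxy)phenyl]-4-{[tert-butyl(dimethyl)silyl]oxy}but-2-yn-1-ol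
Product: 7 (1R,4S)-1,4-bis[4-(benzyloxy)phenyl]but-2-yne-1,4-diol (meso)
Conditions: Bu4NF (1.2 equiv), THF, 0 °C; aq NH4Cl
Reagents that add atoms: none
Why: Fluoride-induced cleavage of the silyl ether, driven by Si–F bond formation, under conditions that leave both propargylic stereocenters alone.

**Step 6**
Reactants: 8 2-fluoro-4-hydroxybenzaldehyde
Product: 9 4-(benzyloxy)-2-fluorobenzaldehyde
Conditions: BnBr, K2CO3, DMF, rt
Reagents that add atoms: benzyl bromide, BrCc1ccccc1
Why: Williamson O-benzylation of the phenol under mild carbonate conditions, at which the weakly nucleophilic phenoxide should not displace the aryl fluoride.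

**Step 7**
Reactants: 7 (1R,4S)-1,4-bis[4-(benzyloxy)phenyl]but-2-yne-1,4-diol (meso); 9 4-(benzyloxy)-2-fluorobenzaldehyde (2.1 equiv)
Product: 12 (2S,2'R,3R,3'S)-7,7'-bis(benzyloxy)-2,2'-bis[4-(benzyloxy)phenyl]-2,2',3,3'-tetrahydro-4H,4'H-[3,3'-bichromene]-4,4'-dione (meso), via bis-ether dialdehyde 10 (not isolated), via alkylidene-flavanone aldehyde 11 (not isolated)
Conditions: NaH (2.2 equiv), DMF, 0 °C to rt; then, same flask, 3-mesityl-5,6,7,8-tetrahydro-4H-cyclohepta[d]thiazol-3-ium perchlorate (20 mol %), K2CO3 (40 mol %), THF (dilution to 0.02 M), 70 °C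
Reagents that add atoms: none
Why: Two alkoxide SNAr displacements of fluoride ortho to the formyl group (Meisenheimer adducts stabilised by CHO) form both O1–C8a aryl ether bonds; the thiazol-2-ylidene then turns one formyl group into a Breslow intermediate that adds its nucleophilic carbon and enol hydrogen syn across the unactivated alkyne (C3–C4 bond, ring C, 6-exo-dig) to give the (E)-exocyclic enone 11, and the second Breslow intermediate adds to the enone β-carbon in an intramolecular Stetter reaction (C3'–C4' bond, ring C', 6-exo-trig). The closest known reaction types are the SNAr etherification of 2-fluorobenzaldehydes and the carbene-catalysed alkyne hydroacylation/Stetter cascade of O-propargyl salicylaldehydes, here run in both directions on one alkyne so that the 1,4-diketone arises redox-neutrally from C≡C plus two CHO groups. C2 and C2' are not touched because no bond to them is made or broken. C3 and C3' are both α to the new ketones and should be set under thermodynamic control by carbonate-mediated enolisation, each ending trans (diequatorial) to the aryl group on its neighbouring C2, which with the meso C2/C2' pair can only give the meso trans,trans isomer. The step needs 6-exo over 7-endo attack on the alkyne, secured by the four-atom link C4a–C8a–O1–C2 that lets the acyl carbon reach only the proximal alkyne carbon, and ring closure over intermolecular benzoin or Stetter coupling, secured by dilution and by the second aldehyde being held next to the enone. It also needs the exocyclic enone to be trapped before base moves its double bond into ring C, which the tethered acyl-anion donor should ensure.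

**Step 8**
Reactants: 12 (2S,2'R,3R,3'S)-7,7'-bis(benzyloxy)-2,2'-bis[4-(benzyloxy)phenyl]-2,2',3,3'-tetrahydro-4H,4'H-[3,3'-bichromene]-4,4'-dione
Product: 13 (2S,2'R,3R,3'S)-7,7'-dihydroxy-2,2'-bis(4-hydroxyphenyl)-2,2',3,3'-tetrahydro-4H,4'H-[3,3'-bichromene]-4,4'-dione (CNP0231820.1)
Conditions: H2 (1 atm), Pd/C (10 wt %), THF–MeOH, rt
Reagents that add atoms: none
Why: Heterogeneous hydrogenolysis of the four primary benzyl aryl ethers under neutral conditions, at which the α-keto centers C3/C3' should not epimerise and the hindered cyclic C2–O1 bonds and aryl ketones should react far more slowly than the unhindered O-benzyl groups.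

**Compound list**

1 | 4-(benzyloxy)benzaldehyde | O=Cc1ccc(OCc2ccccc2)cc1 | starting material
2 | ethynyltrimethylsilane | C#C[Si](C)(C)C | starting material
3 | (1R)-1-[4-(benzyloxy)phenyl]-3-(trimethylsilyl)prop-2-yn-1-ol | O[C@H](c1ccc(OCc2ccccc2)cc1)C#C[Si](C)(C)C | intermediate
4 | tert-butyl{[(1R)-1-[4-(benzyloxy)phenyl]-3-(trimethylsilyl)prop-2-yn-1-yl]oxy}dimethylsilane | CC(C)(C)[Si](C)(C)O[C@H](c1ccc(OCc2ccccc2)cc1)C#C[Si](C)(C)C | intermediate
5 | tert-butyl{[(1S)-1-[4-(benzyloxy)phenyl]prop-2-yn-1-yl]oxy}dimethylsilane | CC(C)(C)[Si](C)(C)O[C@H](c1ccc(OCc2ccccc2)cc1)C#C | intermediate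
6 | (1S,4R)-1,4-bis[4-(benzyloxy)phenyl]-4-{[tert-butyl(dimethyl)silyl]oxy}but-2-yn-1-ol | CC(C)(C)[Si](C)(C)O[C@H](c1ccc(OCc2ccccc2)cc1)C#C[C@@H](O)c1ccc(OCc2ccccc2)cc1 | intermediate
7 | (1R,4S)-1,4-bis[4-(benzyloxy)phenyl]but-2-yne-1,4-diol (meso) | O[C@H](c1ccc(OCc2ccccc2)cc1)C#C[C@@H](O)c1ccc(OCc2ccccc2)cc1 | intermediate
8 | 2-fluoro-4-hydroxybenzaldehyde | O=Cc1ccc(O)cc1F | starting material
9 | 4-(benzyloxy)-2-fluorobenzaldehyde | O=Cc1ccc(OCc2ccccc2)cc1F | intermediate
10 | 2,2'-{[(1R,4S)-1,4-bis[4-(benzyloxy)phenyl]but-2-yne-1,4-diyl]bis(oxy)}bis[4-(benzyloxy)benzaldehyde] (meso) | O=Cc1ccc(OCc2ccccc2)cc1O[C@H](c1ccc(OCc2ccccc2)cc1)C#C[C@@H](Oc1cc(OCc2ccccc2)ccc1C=O)c1ccc(OCc2ccccc2)cc1 | intermediate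
11 | (2R)-7-(benzyloxy)-2-[4-(benzyloxy)phenyl]-3-{(E,2R)-2-[4-(benzyloxy)phenyl]-2-[5-(benzyloxy)-2-formylphenoxy]ethylidene}chroman-4-one (racemic, one enantiomer drawn; vinyl H cis to the C4 carbonyl) | O=C1c2ccc(OCc3ccccc3)cc2O[C@H](c2ccc(OCc3ccccc3)cc2)/C1=C\[C@@H](Oc1cc(OCc2ccccc2)ccc1C=O)c1ccc(OCc2ccccc2)cc1 | intermediate
12 | (2S,2'R,3R,3'S)-7,7'-bis(benzyloxy)-2,2'-bis[4-(benzyloxy)phenyl]-2,2',3,3'-tetrahydro-4H,4'H-[3,3'-bichromene]-4,4'-dione (meso, both rings 2,3-trans) | O=C1c2ccc(OCc3ccccc3)cc2O[C@H](c2ccc(OCc3ccccc3)cc2)[C@H]1[C@@H]1C(=O)c2ccc(OCc3ccccc3)cc2O[C@H]1c1ccc(OCc2ccccc2)cc1 | intermediate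
13 | (2S,2'R,3R,3'S)-7,7'-dihydroxy-2,2'-bis(4-hydroxyphenyl)-2,2',3,3'-tetrahydro-4H,4'H-[3,3'-bichromene]-4,4'-dione (meso) | O=C1c2ccc(O)cc2O[C@H](c2ccc(O)cc2)[C@H]1[C@@H]1C(=O)c2ccc(O)cc2O[C@H]1c1ccc(O)cc1 | target

**Step count and risks**

Total steps: 8. Longest linear sequence: 7 (steps 1–5, 7, 8); step 6 is a one-step side branch.

Steps most likely to fail:

Step 7. In the alkoxide stage, hydride transfer from the propargylic alkoxide to the aldehyde or base-induced propargyl-to-allenyl isomerisation may consume material. In the carbene stage, the exocyclic double bond of 11 may migrate into ring C before the second acyl-anion addition, or carbonate may open a pyranone ring by β-elimination of the aryloxide and so erode the C2/C2' relationship. The fallback sets out from 7 and comes back at 10. 2,4-Dihydroxybenzaldehyde is benzylated selectively at the 4-hydroxyl (BnBr, NaHCO3, MeCN; the 2-hydroxyl is held in a hydrogen bond to the formyl group) to give 4-(benzyloxy)-2-hydroxybenzaldehyde F1. F1 is coupled twice with 7 in a Mitsunobu reaction (PPh3, diisopropyl azodicarboxylate, THF, 0 °C); the two inversions keep the meso relationship, and 10 is isolated and purified. The ether bonds are thus made at the sp3 carbons under neutral conditions without any alkoxide, and the carbene cascade of step 7 is then run on pure 10, free of fluoride and strong base, to reach 12.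

Step 4. Addition of the hindered α-silyloxy alkynylzinc may be sluggish, and incomplete catalyst control would let the chiral (non-meso) diastereomer form alongside 6. The fallback sets out from 5 and comes back at 6. Acyl Sonogashira coupling of 5 with 4-(benzyloxy)benzoyl chloride (PdCl2(PPh3)2, copper iodide CuI, Et3N, THF) gives (4R)-1,4-bis[4-(benzyloxy)phenyl]-4-{[tert-butyl(dimethyl)silyl]oxy}but-2-yn-1-one F2. F2 is reduced in a Midland reduction with (S)-B-isopinocampheyl-9-borabicyclo[3.3.1]nonane (alkynyl as the small group, the antipode chosen to deliver the 1S carbinol) to give 6.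

Step 1. The electron-rich aldehyde may react slowly, so that background methyl transfer from ZnMe2 and incomplete face selection lower the enantiopurity that later becomes diastereopurity. The fallback sets out from 1 and comes back at 5, bypassing 3 and 4. Ethynylmagnesium bromide (THF, 0 °C) adds to 1 to give racemic 1-[4-(benzyloxy)phenyl]prop-2-yn-1-ol F3. Kinetic resolution with Candida antarctica lipase B and vinyl acetate should acylate the R enantiomer, following the usual enantiopreference of this lipase for secondary alcohols, to give (1R)-1-[4-(benzyloxy)phenyl]prop-2-yn-1-yl acetate F5 and leave (1S)-1-[4-(benzyloxy)phenyl]prop-2-yn-1-ol F4. F4 is silylated (TBSCl, imidazole, DMF) to give 5.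

**Further compounds**

F1 | step 7 | 4-(benzyloxy)-2-hydroxybenzaldehyde | O=Cc1ccc(OCc2ccccc2)cc1O
F2 | step 4 | (4R)-1,4-bis[4-(benzyloxy)phenyl]-4-{[tert-butyl(dimethyl)silyl]oxy}but-2-yn-1-one | CC(C)(C)[Si](C)(C)O[C@H](c1ccc(OCc2ccccc2)cc1)C#CC(=O)c1ccc(OCc2ccccc2)cc1
F3 | step 1 | racemic 1-[4-(benzyloxy)phenyl]prop-2-yn-1-ol | OC(C#C)c1ccc(OCc2ccccc2)cc1
F4 | step 1 | (1S)-1-[4-(benzyloxy)phenyl]prop-2-yn-1-ol | O[C@H](c1ccc(OCc2ccccc2)cc1)C#C
F5 | step 1 | (1R)-1-[4-(benzyloxy)phenyl]prop-2-yn-1-yl acetate | CC(=O)O[C@@H](c1ccc(OCc2ccccc2)cc1)C#C
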